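**Retrosynthetic overview**
1. Target 15 ⇐ alcohol 14 (acetylation) ⇐ α‑allenol 13: the 2,5‑dihydrofuran is closed through its O–C16 bond (5‑endo oxypalladation), with C17 entering as formaldehyde in the same step.
2. 13 ⇐ bromo enal 11: the 14‑membered carbocycle is closed by chromium‑mediated intramolecular allenylation (C1–C2 bond, sets C2).
3. 11 ⇐ epoxy chloride 4 + but‑2‑ynoic acid 5 (C13–C14 bond; brings C14, C1, C15, C16).
4. 4 ⇐ (2E,6E)‑farnesyl acetate 1: terminal allylic oxidation, chlorination, Shi epoxidation of the central olefin (sets C7, C8).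
5. Ring order: epoxide, then 14‑membered ring, then dihydrofuran.

Assumption: (2E,6E)‑farnesyl acetate, but‑2‑ynoic acid and the L‑fructose‑derived Shi ketone are purchased; macrocycles are described with cembrane numbering (ring C1–C14, side unit C15–C17).

Step 1
Reactants: 1 (2E,6E)-farnesyl acetate
Product: 2 (2E,6E,10E)-12-hydroxy-3,7,11-trimethyldodeca-2,6,10-trien-1-yl acetate
Conditions: SeO2 (0.2 equiv), t‑BuOOH (3 equiv), salicylic acid (0.1 equiv), CH2Cl2, rt
Reagents that add atoms: tert‑butyl hydroperoxide, CC(C)(C)OO; SeO2 (catalytic oxygen carrier), O=[Se]=O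
Why: Catalytic SeO2 allylic oxidation (ene reaction then [2,3]‑sigmatropic shift) attacks the terminal trisubstituted olefin at its E‑methyl group, the acetate‑bearing 2,3‑olefin being deactivated, and gives the (10E)‑allylic alcohol.

Step 2
Reactants: 2 (2E,6E,10E)-12-hydroxy-3,7,11-trimethyldodeca-2,6,10-trien-1-yl acetate
Product: 3 (2E,6E,10E)-12-chloro-3,7,11-trimethyldodeca-2,6,10-trien-1-yl acetate
Conditions: N‑chlorosuccinimide, Me2S, CH2Cl2, −30 → 0 °C
Reagents that add atoms: N‑chlorosuccinimide, ClN1C(=O)CCC1=O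
Why: Corey–Kim chlorination (chlorosulfonium activation, SN2 by chloride) converts the primary allylic alcohol to the chloride without allylic transposition and without acid.

Step 3
Reactants: 3 (2E,6E,10E)-12-chloro-3,7,11-trimethyldodeca-2,6,10-trien-1-yl acetate
Product: 4 (2E,6S,7S,10E)-12-chloro-6,7-epoxy-3,7,11-trimethyldodeca-2,10-dien-1-yl acetate
Conditions: L‑fructose‑derived Shi ketone (30 mol %), 2KHSO5·KHSO4·K2SO4 (Oxone), K2CO3, Bu4NHSO4, MeCN–(MeO)2CH2–aq. Na2B4O7 buffer (pH 10.5), 0 °C, stopped at about 80 % conversion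
Reagents that add atoms: KHSO5 (potassium peroxymonosulfate, from Oxone), [K+].[O-]S(=O)(=O)OO
Why: Shi asymmetric epoxidation: both outer olefins are deactivated by their allylic chlorine and acetoxy groups, so the electrophilic chiral dioxirane takes the central olefin, and the L‑fructose‑derived ketone (spiro transition state, mirror image of the usual catalyst) delivers oxygen to the face that gives (6S,7S).

Step 4
Reactants: 4 (2E,6S,7S,10E)-12-chloro-6,7-epoxy-3,7,11-trimethyldodeca-2,10-dien-1-yl acetate; 5 but-2-ynoic acid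
Product: 7 methyl (6E,10S,11S,14E)-16-acetoxy-10,11-epoxy-6,10,14-trimethylhexadeca-6,14-dien-2-ynoate, via lithium carboxylate 6 (not isolated)
Conditions: 5 (1.5 equiv), LiN(i‑Pr)2 (3.1 equiv), THF–HMPA, −78 °C; add 4, −78 → −20 °C; then MeI, rt
Reagents that add atoms: iodomethane, CI
Why: γ‑Alkylation (SN2) of the dilithium dianion of but‑2‑ynoic acid by the primary allylic chloride adds C14, C1, C15 and C16 in one operation, the delocalised carboxylate‑stabilised anion alkylating faster than it attacks acetate or epoxide at low temperature, and O‑methylation of the carboxylate gives the ester.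

Step 5
Reactants: 7 methyl (6E,10S,11S,14E)-16-acetoxy-10,11-epoxy-6,10,14-trimethylhexadeca-6,14-dien-2-ynoate
Product: 8 (6E,10S,11S,14E)-10,11-epoxy-6,10,14-trimethylhexadeca-6,14-dien-2-yne-1,16-diol
Conditions: i‑Bu2AlH (4.5 equiv), CH2Cl2, −78 → −20 °C; aq. KNaC4H4O6 work‑up
Reagents that add atoms: none
Why: Hydride reduction with i‑Bu2AlH takes the ynoate to the propargylic alcohol (1,2‑reduction) and cleaves the acetate in the same flask, while the trisubstituted epoxide is inert at low temperature.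

Step 6
Reactants: 8 (6E,10S,11S,14E)-10,11-epoxy-6,10,14-trimethylhexadeca-6,14-dien-2-yne-1,16-diol
Product: 9 (2E,6S,7S,10E)-6,7-epoxy-16-hydroxy-3,7,11-trimethylhexadeca-2,10-dien-14-ynal
Conditions: 4‑acetamido‑2,2,6,6‑tetramethyl‑1‑oxopiperidinium tetrafluoroborate (1.05 equiv), SiO2, CH2Cl2, rt
Reagents that add atoms: none
Why: Oxoammonium‑salt oxidation proceeds by hydride abstraction, which is fast for the electron‑rich allylic carbinol and very slow for the electron‑poor propargylic one, so only the enal forms and the 2E geometry is kept.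

Step 7
Reactants: 9 (2E,6S,7S,10E)-6,7-epoxy-16-hydroxy-3,7,11-trimethylhexadeca-2,10-dien-14-ynal
Product: 11 (2E,6S,7S,10E)-16-bromo-6,7-epoxy-3,7,11-trimethylhexadeca-2,10-dien-14-ynal, via propargylic mesylate 10 (not isolated)
Conditions: MsCl, Et3N, THF, −20 °C; then LiBr, 0 °C
Reagents that add atoms: LiBr, [Li+].[Br-]
Why: Mesylation followed by SN2 displacement with bromide gives the primary propargylic bromide under conditions that leave the enal and the epoxide alone.

Step 8
Reactants: 11 (2E,6S,7S,10E)-16-bromo-6,7-epoxy-3,7,11-trimethylhexadeca-2,10-dien-14-ynal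
Product: 13 (2S,3E,7S,8S,11E)-1-ethenylidene-7,8-epoxy-4,8,12-trimethylcyclotetradeca-3,11-dien-2-ol, via trimethylsilyl ether 12 (not isolated)
Conditions: CrCl2 (10 mol %), 1,8‑bis(4‑isopropyl‑4,5‑dihydrooxazol‑2‑yl)‑3,6‑diphenylcarbazole (12 mol %, the enantiomer that delivers 2S), Mn powder, Me3SiCl, i‑Pr2NEt, THF, 2 mM by slow addition, rt; then K2CO3 (cat.), MeOH
Reagents that add atoms: none
Why: Catalytic asymmetric Nozaki–Hiyama allenylation: the γ‑substituted propargyl species of trivalent chromium adds through its γ‑carbon (SE2′) to the enal, closing the 14‑membered ring and creating the exocyclic allene, while the chiral tridentate ligand directs attack to the Re face of the aldehyde to set C2 as S (the ligand antipode is fixed beforehand on farnesal as a model).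

Step 9
Reactants: 13 (2S,3E,7S,8S,11E)-1-ethenylidene-7,8-epoxy-4,8,12-trimethylcyclotetradeca-3,11-dien-2-ol
Product: 14 (2S,7S,8S)-2,16:7,8-diepoxycembra-1(15),3E,11E-trien-17-ol
Conditions: Pd(OCOCF3)2 (5 mol %), 2,2′‑bipyridine (6 mol %), (CH2O)n (5 equiv), 4 Å sieves, 1,4‑dioxane, 50 °C
Reagents that add atoms: formaldehyde (from paraformaldehyde), C=O
Why: Proposed new method: divalent palladium activates the terminal allene π‑bond, the C2 hydroxyl attacks C16 in a 5‑endo oxypalladation (forming the O–C16 bond and the dihydrofuran, C2 untouched), the bipyridine‑ligated σ‑vinylpalladium at C15 inserts formaldehyde (1,2‑addition) and the palladium alkoxide is protonated by the acid released in the first step, so the cycle is redox‑neutral; the closest known reactions are the cyclisation–allylation of 2,3‑allenols with divalent palladium (oxypalladation, insertion, β‑halide elimination) and bipyridine–palladium vinyl additions to carbonyl groups after nucleopalladation of alkynes.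

Step 10
Reactants: 14 (2S,7S,8S)-2,16:7,8-diepoxycembra-1(15),3E,11E-trien-17-ol
Product: 15 [(2S,7S,8S)-2,16:7,8-diepoxycembra-1(15),3E,11E-trien-17-yl] acetate (CNP0140293.1)
Conditions: Ac2O, pyridine, DMAP (cat.), CH2Cl2, 0 °C → rt
Reagents that add atoms: acetic anhydride, CC(=O)OC(C)=O
Why: DMAP‑catalysed acetylation (nucleophilic acyl substitution) of the primary allylic alcohol touches no stereocentre.

**Compound list**
1 | (2E,6E)-farnesyl acetate | CC(C)=CCC/C(C)=C/CC/C(C)=C/COC(C)=O | starting material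
2 | (2E,6E,10E)-12-hydroxy-3,7,11-trimethyldodeca-2,6,10-trien-1-yl acetate | OC/C(C)=C/CC/C(C)=C/CC/C(C)=C/COC(C)=O | intermediate
3 | (2E,6E,10E)-12-chloro-3,7,11-trimethyldodeca-2,6,10-trien-1-yl acetate | ClC/C(C)=C/CC/C(C)=C/CC/C(C)=C/COC(C)=O | intermediate
4 | (2E,6S,7S,10E)-12-chloro-6,7-epoxy-3,7,11-trimethyldodeca-2,10-dien-1-yl acetate | ClC/C(C)=C/CC[C@]1(C)O[C@H]1CC/C(C)=C/COC(C)=O | intermediate
5 | but-2-ynoic acid | CC#CC(O)=O | starting material
6 | lithium (6E,10S,11S,14E)-16-acetoxy-10,11-epoxy-6,10,14-trimethylhexadeca-6,14-dien-2-ynoate | [Li+].[O-]C(=O)C#CCC/C(C)=C/CC[C@]1(C)O[C@H]1CC/C(C)=C/COC(C)=O | intermediate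
7 | methyl (6E,10S,11S,14E)-16-acetoxy-10,11-epoxy-6,10,14-trimethylhexadeca-6,14-dien-2-ynoate | COC(=O)C#CCC/C(C)=C/CC[C@]1(C)O[C@H]1CC/C(C)=C/COC(C)=O | intermediate
8 | (6E,10S,11S,14E)-10,11-epoxy-6,10,14-trimethylhexadeca-6,14-dien-2-yne-1,16-diol | OCC#CCC/C(C)=C/CC[C@]1(C)O[C@H]1CC/C(C)=C/CO | intermediate
9 | (2E,6S,7S,10E)-6,7-epoxy-16-hydroxy-3,7,11-trimethylhexadeca-2,10-dien-14-ynal | OCC#CCC/C(C)=C/CC[C@]1(C)O[C@H]1CC/C(C)=C/C=O | intermediate
10 | (2E,6S,7S,10E)-6,7-epoxy-3,7,11-trimethyl-1-oxohexadeca-2,10-dien-14-yn-16-yl methanesulfonate | CS(=O)(=O)OCC#CCC/C(C)=C/CC[C@]1(C)O[C@H]1CC/C(C)=C/C=O | intermediate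
11 | (2E,6S,7S,10E)-16-bromo-6,7-epoxy-3,7,11-trimethylhexadeca-2,10-dien-14-ynal | BrCC#CCC/C(C)=C/CC[C@]1(C)O[C@H]1CC/C(C)=C/C=O | intermediate
12 | trimethylsilyl ether of (2S,3E,7S,8S,11E)-1-ethenylidene-7,8-epoxy-4,8,12-trimethylcyclotetradeca-3,11-dien-2-ol | C=C=C1CC/C(C)=C/CC[C@]2(C)O[C@H]2CC/C(C)=C/[C@@H]1O[Si](C)(C)C | intermediate
13 | (2S,3E,7S,8S,11E)-1-ethenylidene-7,8-epoxy-4,8,12-trimethylcyclotetradeca-3,11-dien-2-ol | C=C=C1CC/C(C)=C/CC[C@]2(C)O[C@H]2CC/C(C)=C/[C@@H]1O | intermediate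
14 | (2S,7S,8S)-2,16:7,8-diepoxycembra-1(15),3E,11E-trien-17-ol (2,5-dihydrofuran fused at C1/C2, CH2OH on C15) | OCC1=C2CC/C(C)=C/CC[C@]3(C)O[C@H]3CC/C(C)=C/[C@@H]2OC1 | intermediate
15 | [(2S,7S,8S)-2,16:7,8-diepoxycembra-1(15),3E,11E-trien-17-yl] acetate (CNP0140293.1) | CC(=O)OCC1=C2CC/C(C)=C/CC[C@]3(C)O[C@H]3CC/C(C)=C/[C@@H]2OC1 | target

**Step count:** 10 steps in total. Longest linear sequence: 10 steps (from 1).

**Three steps most likely to fail**

Step 4 (dianion alkylation). The dianion may alkylate at its α‑carbon or attack the acetate. The fallback sets out from 4 and comes back at 8. The acetate of 4 is removed first with i‑Bu2AlH (CH2Cl2, −78 °C) to give (2E,6S,7S,10E)-12-chloro-6,7-epoxy-3,7,11-trimethyldodeca-2,10-dien-1-ol F1. F1 is alkylated with 3‑lithio‑1‑(trimethylsilyl)propyne (from 1‑(trimethylsilyl)propyne and n‑BuLi, 2.2 equiv, THF, −78 → −20 °C; the first equivalent forms the lithium alkoxide) to give (2E,6S,7S,10E)-6,7-epoxy-3,7,11-trimethyl-15-(trimethylsilyl)pentadeca-2,10-dien-14-yn-1-ol F2. K2CO3 in MeOH removes silicon to give (2E,6S,7S,10E)-6,7-epoxy-3,7,11-trimethylpentadeca-2,10-dien-14-yn-1-ol F3. Double deprotonation of F3 with n‑BuLi (2.2 equiv) and addition of (CH2O)n gives diol 8, where the route resumes at step 6.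

Step 8 (asymmetric macrocyclisation). Catalyst control over C2 may be weak in the ring‑closing mode, and the propargyl chromium could add through its α‑carbon. The fallback sets out from 11 and comes back at 13. Ring closure is run with stoichiometric CrCl2 (4 equiv, THF, high dilution, no chiral ligand), which gives 13 together with its C2 epimer (2R,3E,7S,8S,11E)-1-ethenylidene-7,8-epoxy-4,8,12-trimethylcyclotetradeca-3,11-dien-2-ol F4. The two diastereomers are separated by chromatography. F4 is inverted by Mitsunobu esterification (4‑nitrobenzoic acid, PPh3, diisopropyl azodicarboxylate) to (2S,3E,7S,8S,11E)-1-ethenylidene-7,8-epoxy-4,8,12-trimethylcyclotetradeca-3,11-dien-2-yl 4-nitrobenzoate F5, and K2CO3 in MeOH releases 13. SN2′ leakage in the Mitsunobu step is the weak point of this recycling.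

Step 9 (proposed new cyclisation–hydroxymethylation). Protonation of the vinylpalladium may outrun formaldehyde insertion and give the C15‑unsubstituted dihydrofuran. The fallback uses known chemistry, sets out from 13 and comes back at 14. Ph3PAuNTf2 (2 mol %, a catalyst of monovalent gold) with N‑iodosuccinimide in CH2Cl2 effects the known iodocyclisation of the α‑hydroxyallene to (2S,7S,8S)-15-iodo-2,16:7,8-diepoxy-17-norcembra-1(15),3E,11E-triene F6. Stille coupling of F6 with Bu3SnCH2OH and Pd(PPh3)4 (zerovalent palladium, dioxane, 80 °C) gives alcohol 14, which is acetylated as in step 10.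

**Further compounds**
F1 | step 4 | (2E,6S,7S,10E)-12-chloro-6,7-epoxy-3,7,11-trimethyldodeca-2,10-dien-1-ol | ClC/C(C)=C/CC[C@]1(C)O[C@H]1CC/C(C)=C/CO
F2 | step 4 | (2E,6S,7S,10E)-6,7-epoxy-3,7,11-trimethyl-15-(trimethylsilyl)pentadeca-2,10-dien-14-yn-1-ol | C[Si](C)(C)C#CCC/C(C)=C/CC[C@]1(C)O[C@H]1CC/C(C)=C/CO
F3 | step 4 | (2E,6S,7S,10E)-6,7-epoxy-3,7,11-trimethylpentadeca-2,10-dien-14-yn-1-ol | C#CCC/C(C)=C/CC[C@]1(C)O[C@H]1CC/C(C)=C/CO
F4 | step 8 | (2R,3E,7S,8S,11E)-1-ethenylidene-7,8-epoxy-4,8,12-trimethylcyclotetradeca-3,11-dien-2-ol | C=C=C1CC/C(C)=C/CC[C@]2(C)O[C@H]2CC/C(C)=C/[C@H]1O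
F5 | step 8 | (2S,3E,7S,8S,11E)-1-ethenylidene-7,8-epoxy-4,8,12-trimethylcyclotetradeca-3,11-dien-2-yl 4-nitrobenzoate | C=C=C1CC/C(C)=C/CC[C@]2(C)O[C@H]2CC/C(C)=C/[C@@H]1OC(=O)c1ccc(cc1)[N+](=O)[O-]
F6 | step 9 | (2S,7S,8S)-15-iodo-2,16:7,8-diepoxy-17-norcembra-1(15),3E,11E-triene | IC1=C2CC/C(C)=C/CC[C@]3(C)O[C@H]3CC/C(C)=C/[C@@H]2OC1
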